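**Plan**
Retrosynthesis: the C4–OH bond is traced back to a C4–OMe bond, the prenyl C=C to an allyl C=C, and then O1–C2 and C3–C4 of the pyran ring are cut together.
The double cut is possible because O1 (on C8a) and the oxygen-bearing benzylic C4 (on C4a) sit ortho on ring A, so ring C is the [4+2] adduct of styrene with an o-quinone methide of ring A that already carries the C4 oxygen as OMe.
Forward: ring A is bought as 3,5-dimethoxyphenol; O-allylation, Claisen rearrangement and ortho-formylation give the salicylaldehyde, which closes ring C with trimethyl orthoformate and styrene in one operation; then allyl becomes prenyl and 4-OMe becomes 4-OH.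
Stereochemistry: C2 (S) comes from a chiral N-triflyl phosphoramide in the cycloaddition; C4 (R) comes from capture of the flavan-4-yl cation by water trans to the 2-phenyl group in the last step.

Key step: step 4

Assumption: one enantiomer of the acid delivers 2S; the sense of induction cannot be derived with certainty, and that enantiomer would be assigned by a test reaction.
Remark: the side chain is carried as allyl through the cycloaddition because a prenyl alkene is about as nucleophilic as styrene and would compete for the quinone methide. Flavan numbering (O1, C2, C3, C4, C4a, C5–C8, C8a) is used for 9–11.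

Step 1
Reactants: 1 3,5-dimethoxyphenol; 2 allyl bromide
Product: 3 allyl 3,5-dimethoxyphenyl ether (1-allyloxy-3,5-dimethoxybenzene)
Conditions: K2CO3, acetone, reflux
Reagents that add atoms: none
Why: Williamson ether synthesis, in which the potassium phenoxide in acetone should be alkylated at oxygen by the allylic bromide, with C-allylation minor in this medium.

Step 2
Reactants: 3 allyl 3,5-dimethoxyphenyl ether
Product: 4 2-allyl-3,5-dimethoxyphenol
Conditions: PhNEt2, 200 °C, sealed tube
Reagents that add atoms: none
Why: aromatic Claisen rearrangement, a [3,3] shift to either of the two equivalent free ortho carbons followed by rearomatisation, which should give a single ortho-allylphenol.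

Step 3
Reactants: 4 2-allyl-3,5-dimethoxyphenol
Product: 5 3-allyl-2-hydroxy-4,6-dimethoxybenzaldehyde
Conditions: MgCl2, Et3N, (CH2O)n, MeCN, reflux; then 1 M HCl
Reagents that add atoms: paraformaldehyde (as formaldehyde), C=O
Why: Casnati–Skattebøl ortho-formylation, in which the magnesium phenoxide delivers formaldehyde only to the one free ortho carbon and the benzylic alkoxide is oxidised by hydride transfer to a second formaldehyde, so the carbon between the methoxy groups and the allyl group should stay untouched.

Step 4
Reactants: 5 3-allyl-2-hydroxy-4,6-dimethoxybenzaldehyde; 6 styrene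
Product: 9 (2S,4R)-8-allyl-4,5,7-trimethoxy-2-phenylchroman, via dimethyl acetal 7 (not isolated), via 4-methoxy o-quinone methide 8 (not isolated)
Conditions: HC(OMe)3 (3 equiv), styrene (5 equiv), 3,3'-bis(2,4,6-triisopropylphenyl)-1,1'-binaphthyl-2,2'-diyl N-triflylphosphoramide (5 mol%, the enantiomer that delivers 2S), toluene, 0 °C → rt; Et3N quench
Reagents that add atoms: trimethyl orthoformate, COC(OC)OC
Why: Proposed new method: the acid turns 5 into acetal 7 and ionises it to the 4-methoxy o-quinone methide 8, whose O-protonated form, a 2-hydroxyaryl methoxycarbenium ion stabilised by the 5- and 7-methoxy groups, stays hydrogen-bonded and ion-paired to the chiral phosphoramidate while the CH2 terminus of styrene bonds to the exocyclic carbon (C3–C4) and the phenolic oxygen closes on the benzylic carbon (O1–C2). The closest known reactions are the racemic acid-catalysed three-component chroman synthesis from a salicylaldehyde, an orthoformate and an alkene, and chiral phosphoric acid catalysed cycloadditions of aryl-substituted o-quinone methides with styrenes. Ring C closes as an inverse-demand oxa-[4+2] cycloaddition, either concerted and asynchronous or as Prins-type C–C bond formation followed by capture of the benzylic cation by the phenol oxygen within the ion pair. C2 is set under catalyst control by the chiral anion bound at the quinone methide oxygen and is configurationally stable once the ether is formed; C4 is free to equilibrate through the C4 cation and should rest as the 4-methoxy epimer trans to phenyl (pseudo-axial, clear of the peri 5-OMe), a ratio without consequence because step 6 passes through the same cation. Regiochemistry follows styrene polarity (positive charge develops at the carbon bearing phenyl), and chemoselectivity rests on the side chain being a monosubstituted allyl alkene, far less nucleophilic than styrene, with excess styrene and the reversibility of Friedel–Crafts attack by ring A expected to keep oligomers down.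

Step 5
Reactants: 9 (2S,4R)-8-allyl-4,5,7-trimethoxy-2-phenylchroman
Product: 10 (2S,4R)-4,5,7-trimethoxy-8-(3-methylbut-2-enyl)-2-phenylchroman
Conditions: 2-methylbut-2-ene (excess), second-generation Grubbs catalyst RuCl2(=CHPh)(H2IMes)(PCy3) (5 mol%), CH2Cl2, 40 °C, sealed vessel
Reagents that add atoms: 2-methylbut-2-ene, CC=C(C)C
Why: olefin cross-metathesis, in which the terminal allyl alkene should exchange its CH2 terminus for the isopropylidene unit of the trisubstituted partner used in large excess, leaving the ethers and both stereocentres untouched.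

Step 6
Reactants: 10 (2S,4R)-4,5,7-trimethoxy-8-(3-methylbut-2-enyl)-2-phenylchroman
Product: 11 (2S,4R)-5,7-dimethoxy-8-(3-methylbut-2-enyl)-2-phenylchroman-4-ol
Conditions: 0.05 M aq. HCl/THF (1:3), 0 °C → rt; NaHCO3 quench
Reagents that add atoms: water, O
Why: acid-catalysed SN1 solvolysis of the ortho/para-oxygenated benzylic ether, in which water should capture the flavan-4-yl cation along the pseudo-axial trajectory anti to the equatorial 2-phenyl group and reversible ionisation should settle the mixture on the 2,4-trans alcohol (4R) with its OH clear of the peri 5-OMe, while C2 and the prenyl group are not touched.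

**Compound list**
1 | 3,5-dimethoxyphenol | COc1cc(O)cc(OC)c1 | starting material
2 | allyl bromide | C=CCBr | starting material
3 | allyl 3,5-dimethoxyphenyl ether | C=CCOc1cc(OC)cc(OC)c1 | intermediate
4 | 2-allyl-3,5-dimethoxyphenol | Oc1cc(OC)cc(OC)c1CC=C | intermediate
5 | 3-allyl-2-hydroxy-4,6-dimethoxybenzaldehyde | O=Cc1c(OC)cc(OC)c(CC=C)c1O | intermediate
6 | styrene | C=Cc1ccccc1 | starting material
7 | 2-allyl-6-(dimethoxymethyl)-3,5-dimethoxyphenol (dimethyl acetal of 5) | COC(OC)c1c(OC)cc(OC)c(CC=C)c1O | intermediate
8 | 2-allyl-3,5-dimethoxy-6-(methoxymethylidene)cyclohexa-2,4-dien-1-one (4-methoxy o-quinone methide, exocyclic double bond geometry not assigned) | COC=C1C(=O)C(CC=C)=C(OC)C=C1OC | intermediate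
9 | (2S,4R)-8-allyl-4,5,7-trimethoxy-2-phenylchroman | COc1cc(OC)c2c(c1CC=C)O[C@H](c1ccccc1)C[C@H]2OC | intermediate
10 | (2S,4R)-4,5,7-trimethoxy-8-(3-methylbut-2-enyl)-2-phenylchroman | COc1cc(OC)c2c(c1CC=C(C)C)O[C@H](c1ccccc1)C[C@H]2OC | intermediate
11 | (2S,4R)-5,7-dimethoxy-8-(3-methylbut-2-enyl)-2-phenylchroman-4-ol | COc1cc(OC)c2c(c1CC=C(C)C)O[C@H](c1ccccc1)C[C@H]2O | target

Total step count: 6
Longest linear sequence: 6 steps (1 to 11)

**Steps most likely to fail**

Step 4 (the step proposed as a new method). The ion pair may discriminate the styrene faces poorly, the donor-stabilised quinone methide may add sluggishly to an unactivated styrene, and Friedel–Crafts self-condensation through the free C6 position of ring A may outrun cycloaddition. The fallback uses known flavanone chemistry, sets out from 5 and comes back at 9.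
- Aldehyde 5 would be treated with MeMgBr (THF, 0 °C) to give racemic 1-(3-allyl-2-hydroxy-4,6-dimethoxyphenyl)ethanol F1, which MnO2 (CH2Cl2) should oxidise to 1-(3-allyl-2-hydroxy-4,6-dimethoxyphenyl)ethanone F2.
- Claisen–Schmidt condensation with benzaldehyde (KOH, EtOH) should give (E)-1-(3-allyl-2-hydroxy-4,6-dimethoxyphenyl)-3-phenylprop-2-en-1-one F3, which should cyclise by oxa-Michael addition (NaOAc, EtOH, reflux) to racemic 8-allyl-5,7-dimethoxyflavanone F4.
- Kinetic resolution by Noyori transfer hydrogenation with RuCl(p-cymene)[(S,S)-TsDPEN] and HCO2H/Et3N should reduce the (2S) ketone faster, giving (2S,4S)-8-allyl-5,7-dimethoxyflavan-4-ol F5 and leaving the (2R) ketone behind.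
- F5 in MeOH with catalytic PPTS should exchange OH for OMe through the C4 cation and rejoin the route at 9.

Step 6. Capture of the C4 cation may show poor facial selectivity, and E1 loss of H3 toward the 2H-chromene or cation-mediated dimerisation may compete. The fallback sets C4 by hydride reduction and SN2 inversion instead; it sets out from 10 and comes back at 11.
- The solvolysis of 10 would be run as in step 6, and the mixture of 11 with its C4 epimer (2S,4S)-5,7-dimethoxy-8-(3-methylbut-2-enyl)-2-phenylchroman-4-ol F6 would be oxidised with MnO2 (CH2Cl2) to (S)-5,7-dimethoxy-8-(3-methylbut-2-enyl)flavanone F7.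
- NaBH4 (MeOH, 0 °C) should deliver hydride axially and return the cis alcohol F6 alone.
- Mitsunobu inversion (4-nitrobenzoic acid, PPh3, DIAD, THF, 0 °C) should give (2S,4R)-5,7-dimethoxy-8-(3-methylbut-2-enyl)-2-phenylchroman-4-yl 4-nitrobenzoate F8, and K2CO3/MeOH should release 11.

Step 5. Ruthenium hydride species may isomerise the allyl group into conjugation with ring A, and turnover may stall at the doubly ortho-substituted arene. The fallback builds the trisubstituted alkene by carbonyl olefination; it sets out from 9 and comes back at 10.
- Dihydroxylation (OsO4 cat., NMO, acetone/H2O) should give (2S,4R)-8-(2,3-dihydroxypropyl)-4,5,7-trimethoxy-2-phenylchroman F9 as a mixture of epimers at the new carbinol carbon.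
- NaIO4 (THF/H2O) should cleave the diol to 2-[(2S,4R)-4,5,7-trimethoxy-2-phenylchroman-8-yl]acetaldehyde F10.
- Wittig olefination with isopropylidenetriphenylphosphorane (from isopropyltriphenylphosphonium iodide and n-BuLi, THF, −78 → 0 °C) should return 10.

**Further compounds**
F1 | step 4 | 1-(3-allyl-2-hydroxy-4,6-dimethoxyphenyl)ethanol (racemic) | CC(O)c1c(OC)cc(OC)c(CC=C)c1O
F2 | step 4 | 1-(3-allyl-2-hydroxy-4,6-dimethoxyphenyl)ethanone | CC(=O)c1c(OC)cc(OC)c(CC=C)c1O
F3 | step 4 | (E)-1-(3-allyl-2-hydroxy-4,6-dimethoxyphenyl)-3-phenylprop-2-en-1-one | O=C(/C=C/c1ccccc1)c1c(OC)cc(OC)c(CC=C)c1O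
F4 | step 4 | 8-allyl-5,7-dimethoxyflavanone (racemic) | COc1cc(OC)c2c(c1CC=C)OC(c1ccccc1)CC2=O
F5 | step 4 | (2S,4S)-8-allyl-5,7-dimethoxyflavan-4-ol | COc1cc(OC)c2c(c1CC=C)O[C@H](c1ccccc1)C[C@@H]2O
F6 | step 6 | (2S,4S)-5,7-dimethoxy-8-(3-methylbut-2-enyl)-2-phenylchroman-4-ol | COc1cc(OC)c2c(c1CC=C(C)C)O[C@H](c1ccccc1)C[C@@H]2O
F7 | step 6 | (S)-5,7-dimethoxy-8-(3-methylbut-2-enyl)flavanone | COc1cc(OC)c2c(c1CC=C(C)C)O[C@H](c1ccccc1)CC2=O
F8 | step 6 | (2S,4R)-5,7-dimethoxy-8-(3-methylbut-2-enyl)-2-phenylchroman-4-yl 4-nitrobenzoate | COc1cc(OC)c2c(c1CC=C(C)C)O[C@H](c1ccccc1)C[C@H]2OC(=O)c1ccc(cc1)[N+](=O)[O-]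
F9 | step 5 | (2S,4R)-8-(2,3-dihydroxypropyl)-4,5,7-trimethoxy-2-phenylchroman (epimers at the side-chain carbinol) | COc1cc(OC)c2c(c1CC(O)CO)O[C@H](c1ccccc1)C[C@H]2OC
F10 | step 5 | 2-[(2S,4R)-4,5,7-trimethoxy-2-phenylchroman-8-yl]acetaldehyde | COc1cc(OC)c2c(c1CC=O)O[C@H](c1ccccc1)C[C@H]2OC
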